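## Retrosynthetic overview

1. Target 27 ⇒ open the ten-membered ring B at C5=C6 (ring-closing metathesis, last step) to seco-triene 26.
2. Ring C (γ-lactone; C7, C8, C17) ⇒ hydroxyl-directed epoxidation and lactonisation of E-dienyl ester 22; C8–C17 by Negishi coupling, C8–C9 by alkynylation of aldehyde 16 followed by trans-hydrostannation.
3. C2 and C14 acetates ⇒ 1,3-syn reduction and catalyst-controlled allylboration; ring A ⇒ ring-closing metathesis at C11=C12.
4. C1 (quaternary) and C10 ⇒ catalytic enantioselective Claisen rearrangement of the achiral allyl vinyl ether 8, built from enone 4, methallyl bromide 5 and prenol-derived alcohol 3.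
5. Ring order: A (cyclohexene) → C (lactone) → B (cyclodecene).

Assumptions and conventions: 4 and 17 are bought (4 is otherwise one operation from butanone, methyl formate and NaOMe, then acidic methanol). Positions are given in briarane numbering: C1 is the quaternary carbon, C2–C10 lie in ring B, C11–C14 in ring A, C17 is the lactone CH, C18 its methyl, C19 the lactone carbonyl. TBS = tert-butyldimethylsilyl. G = N,N′-bis[(1R,2R)-2-(2,5-diphenylpyrrol-1-yl)cyclohexyl]guanidinium tetrakis[3,5-bis(trifluoromethyl)phenyl]borate or its mirror image; the sense of induction on this substrate is not known, so the antipode that gives (2R,3S)-9 is chosen after a first run. (S)-TRIP = (S)-3,3′-bis(2,4,6-triisopropylphenyl)-1,1′-binaphthyl-2,2′-diyl hydrogen phosphate. SIMes = 1,3-dimesitylimidazolidin-2-ylidene. The route is a proposal and has not been run.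

## Route

Step 1
Reactants: 1 3-methylbut-2-en-1-ol (prenol)
Product: 2 prenyl TBS ether
Conditions: TBSCl, imidazole, CH2Cl2, 0 °C to rt
Reagents that add atoms: tert-butyldimethylsilyl chloride, C[Si](C)(Cl)C(C)(C)C
Why: Imidazole-promoted O-silylation of a primary alcohol, with no stereocentre involved.

Step 2
Reactants: 2 prenyl TBS ether
Product: 3 (2E)-4-(TBS-oxy)-2-methylbut-2-en-1-ol
Conditions: SeO2 (cat.), t-BuOOH, CH2Cl2, 0 °C to rt
Reagents that add atoms: tert-butyl hydroperoxide, CC(C)(C)OO (oxygen passed on through selenium dioxide, O=[Se]=O)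
Why: Selenium dioxide allylic oxidation (ene reaction then [2,3]-shift) oxidises the methyl group trans to the chain of the trisubstituted alkene and so gives the E-allylic alcohol.

Step 3
Reactants: 4 (3E)-4-methoxy-3-methylbut-3-en-2-one; 5 3-bromo-2-methylprop-1-ene
Product: 7 (1E)-1-methoxy-2,6-dimethylhepta-1,6-dien-3-one, via lithium enolate 6 (not isolated)
Conditions: LiN(i-Pr)2, THF, −78 °C; then 5, −78 to −30 °C
Reagents that add atoms: none
Why: Kinetic α′-deprotonation of a β-alkoxy enone (Stork–Danheiser type) and C-alkylation with a reactive allylic bromide attaches C4, C5 and C16, with no stereocentre formed.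

Step 4
Reactants: 7 methoxy enone; 3 allylic alcohol
Product: 8 allyl vinyl ether (O-allyl vinylogous ester)
Conditions: PPTS (5 mol%), toluene, 40 °C, reduced pressure (MeOH removed)
Reagents that add atoms: none
Why: Acid-catalysed alkoxy exchange of a vinylogous ester (addition–elimination) is driven by removal of methanol, keeps the thermodynamic E-enol ether, and is run cold enough that 8 does not yet rearrange.

Step 5
Reactants: 8 allyl vinyl ether
Product: 9 (2R,3S)-α-formyl ketone with C1 and C10 set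
Conditions: G (20 mol%), hexanes, 35 °C, 4 d
Reagents that add atoms: none
Why: Proposed new method: the chiral guanidinium ion, hydrogen-bonded to the enone oxygen and the ether oxygen, should stabilise the dipolar chair transition state of the [3,3]-shift of this acyclic, aldehyde-derived O-allyl vinylogous ester and select one of the two mirror-image chairs, while the E-enol ether (acyl equatorial) and the E-allyl unit (CH2OTBS equatorial) fix the relative configuration of quaternary C1 and tertiary C10; the closest known reaction type is the guanidinium-catalysed enantioselective Claisen rearrangement of O-allyl α-ketoesters and of cyclic O-allyl β-ketoesters.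

Step 6
Reactants: 9 α-formyl ketone
Product: 10 homoallylic alcohol (14S)
Conditions: allylB(pin), (S)-TRIP (5 mol%), toluene, −30 °C
Reagents that add atoms: allylboronic acid pinacol ester, C=CCB1OC(C)(C)C(C)(C)O1
Why: Chiral phosphoric acid-catalysed allylboration (closed chair transition state) is selective for the aldehyde over the hindered ketone and delivers allyl to the Si face under catalyst control, setting 14S.

Step 7
Reactants: 10 homoallylic alcohol
Product: 11 ring A hydroxy ketone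
Conditions: second-generation Grubbs catalyst RuCl2(=CHPh)(PCy3)(SIMes) (3 mol%), CH2Cl2, 40 °C
Reagents that add atoms: none
Why: Ring-closing metathesis between the allyl group and the C11 isopropenyl group closes the six-membered ring A far faster than any larger ring and leaves the remote 1,1-disubstituted alkene untouched.

Step 8
Reactants: 11 ring A hydroxy ketone
Product: 13 syn-1,3-diol (2R), via boron chelate 12 (not isolated)
Conditions: Et2BOMe, THF/MeOH, −78 °C; then NaBH4; MeOH work-up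
Reagents that add atoms: none
Why: Narasaka–Prasad reduction, in which external hydride attacks the boron chelate of the β-hydroxy ketone axially, gives the 1,3-syn diol and therefore 2R.

Step 9
Reactants: 13 syn-1,3-diol
Product: 14 diacetate
Conditions: Ac2O, pyridine, DMAP (cat.), CH2Cl2, rt
Reagents that add atoms: acetic anhydride, CC(=O)OC(C)=O
Why: DMAP-catalysed acetylation of both secondary alcohols installs the C2 and C14 acetates of the target and leaves the silyl ether alone.

Step 10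
Reactants: 14 diacetate
Product: 15 primary alcohol
Conditions: HF·pyridine, pyridine, THF, 0 °C to rt
Reagents that add atoms: none
Why: Buffered fluoride desilylation removes the primary TBS ether without touching the acetates.

Step 11
Reactants: 15 primary alcohol
Product: 16 C9 aldehyde
Conditions: Dess–Martin periodinane, NaHCO3, CH2Cl2, 0 °C (used at once)
Reagents that add atoms: none
Why: Buffered Dess–Martin oxidation gives the β,γ-unsaturated aldehyde without epimerisation or olefin migration at C10.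

Step 12
Reactants: 17 (3E)-pent-3-en-1-yne
Product: 18 (3E)-1-iodopent-3-en-1-yne
Conditions: NIS, AgNO3 (10 mol%), acetone, rt
Reagents that add atoms: N-iodosuccinimide, O=C1CCC(=O)N1I
Why: Silver-catalysed electrophilic iodination of a terminal alkyne.

Step 13
Reactants: 16 C9 aldehyde; 18 iodoalkyne
Product: 19 propargylic alcohol (9R)
Conditions: CrCl2, NiCl2 (1 mol%), THF, rt
Reagents that add atoms: none
Why: Nozaki–Hiyama–Kishi alkynylation is selective for the aldehyde in the presence of acetates, and Felkin–Anh addition anti to the quaternary C1 sets 9R.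

Step 14
Reactants: 19 propargylic alcohol
Product: 20 alkenylstannane
Conditions: [Cp*RuCl]4 (2.5 mol%), Bu3SnH, CH2Cl2, rt
Reagents that add atoms: tributyltin hydride, CCCC[SnH](CCCC)CCCC
Why: Hydroxyl-directed ruthenium-catalysed trans-hydrostannation puts tin on the alkyne carbon next to the OH and hydrogen anti to it, which fixes the C7=C8 geometry with C6 trans to C9.

Step 15
Reactants: 20 alkenylstannane
Product: 21 alkenyl iodide
Conditions: I2, CH2Cl2, 0 °C
Reagents that add atoms: iodine, II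
Why: Iododestannylation proceeds with retention of the alkene geometry.

Step 16
Reactants: 21 alkenyl iodide
Product: 22 dienyl tert-butyl ester (C17 epimer mixture)
Conditions: BrZnCH(CH3)CO2t-Bu (3 equiv), Pd(P(t-Bu)3)2 (5 mol%), THF, rt
Reagents that add atoms: (1-tert-butoxy-1-oxopropan-2-yl)zinc bromide, CC([Zn]Br)C(=O)OC(C)(C)C
Why: Negishi-type coupling of the alkenyl iodide with a Reformatsky reagent (palladium-catalysed α-alkenylation of an ester zinc enolate) forms C8–C17 with retention of olefin geometry, the free C9 hydroxyl being carried as its zinc alkoxide and the C17 mixture being corrected in step 19.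

Step 17
Reactants: 22 dienyl tert-butyl ester
Product: 24 β-hydroxy-γ-lactone with free 9-OH, via epoxide 23 (not isolated)
Conditions: VO(acac)2 (5 mol%), t-BuOOH, CH2Cl2, 0 °C; then CF3CO2H, 0 °C
Reagents that add atoms: tert-butyl hydroperoxide, CC(C)(C)OO
Why: Vanadium-catalysed hydroxyl-directed epoxidation occurs only at the allylic C7=C8 bond and, because of A(1,2) strain from the C8 substituent, on the erythro face (sets C8), and acid then makes the ester carbonyl open the allylic epoxide at C7 with inversion (sets 7S) and loss of isobutene to close the five-membered lactone.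

Step 18
Reactants: 24 hydroxy lactone
Product: 25 triacetate (C17 epimer mixture)
Conditions: Ac2O, pyridine, DMAP (cat.), CH2Cl2, 0 °C to rt
Reagents that add atoms: acetic anhydride, CC(=O)OC(C)=O
Why: Acetylation of the secondary C9 alcohol, with the tertiary C8 alcohol left free under these conditions.

Step 19
Reactants: 25 triacetate
Product: 26 triacetate, 17R epimer
Conditions: DBU, toluene, 60 °C
Reagents that add atoms: none
Why: Base-mediated α-epimerisation of the lactone through its enolate should favour the 17R epimer, in which the methyl group is trans to the C8–C9 bond (estimated preference about 1 kcal/mol).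

Step 20
Reactants: 26 seco-triene
Product: 27 target
Conditions: second-generation Hoveyda–Grubbs catalyst RuCl2(=CH-C6H4-2-O-i-Pr)(SIMes) (10 mol%), toluene (1 mM), 90 °C
Reagents that add atoms: none
Why: Ring-closing metathesis of the 1,1-disubstituted C5 olefin with the propenyl group on C7 closes the ten-membered ring B, and the medium ring favours the Z geometry at C5=C6.

## Compound list

1 | 3-methylbut-2-en-1-ol | CC(C)=CCO | starting material
2 | tert-butyl(dimethyl)[(3-methylbut-2-en-1-yl)oxy]silane | CC(C)=CCO[Si](C)(C)C(C)(C)C | intermediate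
3 | (2E)-4-{[tert-butyl(dimethyl)silyl]oxy}-2-methylbut-2-en-1-ol | OC/C(C)=C/CO[Si](C)(C)C(C)(C)C | intermediate
4 | (3E)-4-methoxy-3-methylbut-3-en-2-one | CO/C=C(\C)C(C)=O | starting material
5 | 3-bromo-2-methylprop-1-ene | C=C(C)CBr | starting material
6 | lithium (3E)-4-methoxy-3-methylbuta-1,3-dien-2-olate | C=C(O[Li])/C(C)=C/OC | intermediate
7 | (1E)-1-methoxy-2,6-dimethylhepta-1,6-dien-3-one | CO/C=C(\C)C(=O)CCC(C)=C | intermediate
8 | (1E)-1-{[(2E)-4-{[tert-butyl(dimethyl)silyl]oxy}-2-methylbut-2-en-1-yl]oxy}-2,6-dimethylhepta-1,6-dien-3-one | C=C(C)CCC(=O)/C(C)=C/OC/C(C)=C/CO[Si](C)(C)C(C)(C)C | intermediate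
9 | (2R,3S)-3-({[tert-butyl(dimethyl)silyl]oxy}methyl)-2,4-dimethyl-2-(4-methylpent-4-enoyl)pent-4-enal | O=C[C@](C)(C(=O)CCC(C)=C)[C@@H](CO[Si](C)(C)C(C)(C)C)C(C)=C | intermediate
10 | (6R,7S)-6-[(2S)-1-{[tert-butyl(dimethyl)silyl]oxy}-3-methylbut-3-en-2-yl]-7-hydroxy-2,6-dimethyldeca-1,9-dien-5-one | C=CC[C@H](O)[C@](C)(C(=O)CCC(C)=C)[C@@H](CO[Si](C)(C)C(C)(C)C)C(C)=C | intermediate
11 | 1-[(1R,2S,6S)-2-({[tert-butyl(dimethyl)silyl]oxy}methyl)-6-hydroxy-1,3-dimethylcyclohex-3-en-1-yl]-4-methylpent-4-en-1-one | O[C@H]1CC=C(C)[C@H](CO[Si](C)(C)C(C)(C)C)[C@@]1(C)C(=O)CCC(C)=C | intermediate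
12 | diethylboron chelate of 11 (O14–BEt2, boron also held by the C2 ketone oxygen) | CCB(CC)O[C@H]1CC=C(C)[C@H](CO[Si](C)(C)C(C)(C)C)[C@@]1(C)C(=O)CCC(C)=C | intermediate
13 | (1R)-1-[(1S,2S,6S)-2-({[tert-butyl(dimethyl)silyl]oxy}methyl)-6-hydroxy-1,3-dimethylcyclohex-3-en-1-yl]-4-methylpent-4-en-1-ol | O[C@H]1CC=C(C)[C@H](CO[Si](C)(C)C(C)(C)C)[C@@]1(C)[C@H](O)CCC(C)=C | intermediate
14 | (1R)-1-[(1S,2S,6S)-6-acetoxy-2-({[tert-butyl(dimethyl)silyl]oxy}methyl)-1,3-dimethylcyclohex-3-en-1-yl]-4-methylpent-4-en-1-yl acetate | CC(=O)O[C@H]1CC=C(C)[C@H](CO[Si](C)(C)C(C)(C)C)[C@@]1(C)[C@H](OC(C)=O)CCC(C)=C | intermediate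
15 | (1R)-1-[(1S,2S,6S)-6-acetoxy-2-(hydroxymethyl)-1,3-dimethylcyclohex-3-en-1-yl]-4-methylpent-4-en-1-yl acetate | CC(=O)O[C@H]1CC=C(C)[C@H](CO)[C@@]1(C)[C@H](OC(C)=O)CCC(C)=C | intermediate
16 | (1R)-1-[(1S,2S,6S)-6-acetoxy-2-formyl-1,3-dimethylcyclohex-3-en-1-yl]-4-methylpent-4-en-1-yl acetate | CC(=O)O[C@H]1CC=C(C)[C@H](C=O)[C@@]1(C)[C@H](OC(C)=O)CCC(C)=C | intermediate
17 | (3E)-pent-3-en-1-yne | C/C=C/C#C | starting material
18 | (3E)-1-iodopent-3-en-1-yne | C/C=C/C#CI | intermediate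
19 | (1R)-1-[(1S,2S,6S)-6-acetoxy-2-[(1R,4E)-1-hydroxyhex-4-en-2-yn-1-yl]-1,3-dimethylcyclohex-3-en-1-yl]-4-methylpent-4-en-1-yl acetate | CC(=O)O[C@H]1CC=C(C)[C@H]([C@@H](O)C#C/C=C/C)[C@@]1(C)[C@H](OC(C)=O)CCC(C)=C | intermediate
20 | (1R)-1-[(1S,2S,6S)-6-acetoxy-2-[(1R,2Z,4E)-1-hydroxy-2-(tributylstannyl)hexa-2,4-dien-1-yl]-1,3-dimethylcyclohex-3-en-1-yl]-4-methylpent-4-en-1-yl acetate | CC(=O)O[C@H]1CC=C(C)[C@H]([C@@H](O)/C(=C/C=C/C)[Sn](CCCC)(CCCC)CCCC)[C@@]1(C)[C@H](OC(C)=O)CCC(C)=C | intermediate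
21 | (1R)-1-[(1S,2S,6S)-6-acetoxy-2-[(1R,2Z,4E)-1-hydroxy-2-iodohexa-2,4-dien-1-yl]-1,3-dimethylcyclohex-3-en-1-yl]-4-methylpent-4-en-1-yl acetate | CC(=O)O[C@H]1CC=C(C)[C@H]([C@@H](O)/C(I)=C/C=C/C)[C@@]1(C)[C@H](OC(C)=O)CCC(C)=C | intermediate
22 | (1R)-1-[(1S,2S,6S)-6-acetoxy-2-[(1R,2E,4E)-2-(1-tert-butoxy-1-oxopropan-2-yl)-1-hydroxyhexa-2,4-dien-1-yl]-1,3-dimethylcyclohex-3-en-1-yl]-4-methylpent-4-en-1-yl acetate (both C17 epimers) | CC(=O)O[C@H]1CC=C(C)[C@H]([C@@H](O)/C(=C/C=C/C)C(C)C(=O)OC(C)(C)C)[C@@]1(C)[C@H](OC(C)=O)CCC(C)=C | intermediate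
23 | (1R)-1-[(1S,2S,6S)-6-acetoxy-2-{(R)-hydroxy[(2R,3R)-2-(1-tert-butoxy-1-oxopropan-2-yl)-3-[(1E)-prop-1-en-1-yl]oxiran-2-yl]methyl}-1,3-dimethylcyclohex-3-en-1-yl]-4-methylpent-4-en-1-yl acetate (erythro epoxy alcohol, both C17 epimers) | CC(=O)O[C@H]1CC=C(C)[C@H]([C@@H](O)[C@]2(O[C@@H]2/C=C/C)C(C)C(=O)OC(C)(C)C)[C@@]1(C)[C@H](OC(C)=O)CCC(C)=C | intermediate
24 | (1R)-1-[(1S,2S,6S)-6-acetoxy-2-{(R)-hydroxy[(2S,3R)-3-hydroxy-4-methyl-5-oxo-2-[(1E)-prop-1-en-1-yl]oxolan-3-yl]methyl}-1,3-dimethylcyclohex-3-en-1-yl]-4-methylpent-4-en-1-yl acetate (both C17 epimers) | CC(=O)O[C@H]1CC=C(C)[C@H]([C@@H](O)[C@@]2(O)[C@H](/C=C/C)OC(=O)C2C)[C@@]1(C)[C@H](OC(C)=O)CCC(C)=C | intermediate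
25 | (1R)-1-[(1S,2S,6S)-6-acetoxy-2-{(R)-acetoxy[(2S,3S)-3-hydroxy-4-methyl-5-oxo-2-[(1E)-prop-1-en-1-yl]oxolan-3-yl]methyl}-1,3-dimethylcyclohex-3-en-1-yl]-4-methylpent-4-en-1-yl acetate (both C17 epimers) | CC(=O)O[C@H]1CC=C(C)[C@H]([C@@H](OC(C)=O)[C@@]2(O)[C@H](/C=C/C)OC(=O)C2C)[C@@]1(C)[C@H](OC(C)=O)CCC(C)=C | intermediate
26 | (1R)-1-[(1S,2S,6S)-6-acetoxy-2-{(R)-acetoxy[(2S,3S,4R)-3-hydroxy-4-methyl-5-oxo-2-[(1E)-prop-1-en-1-yl]oxolan-3-yl]methyl}-1,3-dimethylcyclohex-3-en-1-yl]-4-methylpent-4-en-1-yl acetate | CC(=O)O[C@H]1CC=C(C)[C@H]([C@@H](OC(C)=O)[C@@]2(O)[C@H](/C=C/C)OC(=O)[C@@H]2C)[C@@]1(C)[C@H](OC(C)=O)CCC(C)=C | intermediate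
27 | (1S,2R,5Z,7S,8S,9R,10S,14S,17R)-2,9,14-triacetoxy-8-hydroxybriara-5,11-diene 19,7-lactone | CC(=O)O[C@H]1CC=C(C)[C@@H]2[C@@H](OC(C)=O)[C@@]3(O)[C@H](/C=C(/C)CC[C@@H](OC(C)=O)[C@@]12C)OC(=O)[C@@H]3C | target

## Step count and risks

Total steps: 20. Longest linear sequence: 18 (1 → 2 → 3 → 8 → … → 27; steps 3 and 12 are side branches).

**Step 5 (the new catalytic Claisen rearrangement; risk of low turnover or low ee).** The fallback uses known chemistry and sets C1 and C10 by chirality transfer instead of catalyst control. It sets out from 3 (and uses 7) and comes back at 11. Oxidation of 3 with MnO2 in CH2Cl2 gives (2E)-4-{[tert-butyl(dimethyl)silyl]oxy}-2-methylbut-2-enal F1. Catalytic enantioselective methyl addition (Me2Zn, (+)-3-exo-morpholinoisoborneol 5 mol%, toluene, 0 °C, Re-face attack) gives (2R,3E)-5-{[tert-butyl(dimethyl)silyl]oxy}-3-methylpent-3-en-2-ol F2. Alkoxy exchange with 7 (PPTS, toluene, 40 °C) gives the secondary allyl vinyl ether F3. Heating F3 in toluene at 110 °C brings about the thermal Claisen rearrangement through the chair with the carbinol methyl equatorial, which passes the carbinol configuration on to C1 and C10 and gives the propenyl aldehyde F4. Allylboration as in step 6 gives the homoallylic alcohol F5, and ring-closing metathesis as in step 7, now with loss of propene, returns to 11.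

**Step 16 (Negishi coupling of a hindered 2-iodo-diene with a secondary zinc enolate).** The fallback sets out from 20 and comes back at 22, bypassing 21. Stille coupling of stannane 20 with tert-butyl 2-bromoprop-2-enoate (Pd(PPh3)4, CuI, DMF, 40 °C) gives the cross-conjugated dienyl acrylate F6. Chemoselective 1,4-reduction of the acrylate unit with [(Ph3P)CuH]6 in wet benzene, followed by α-protonation of the copper enolate, gives 22 as the same C17 epimer mixture.

**Step 20 (closure of the ten-membered ring with a trisubstituted olefin between two hindered alkenes).** The fallback is a relay ring-closing metathesis; it addresses slow catalyst loading at C6, not ring strain. It sets out from 16 and comes back at 27. Bought (2E)-pent-2-en-4-yn-1-ol is O-allylated (NaH, allyl bromide, THF) to (3E)-5-(prop-2-en-1-yloxy)pent-3-en-1-yne F7 and iodinated (NIS, AgNO3) to (3E)-1-iodo-5-(prop-2-en-1-yloxy)pent-3-en-1-yne F8. Steps 13 to 19 are then run unchanged with F8 in place of 18. Chromium-mediated coupling with 16 gives the relay propargylic alcohol F9, trans-hydrostannation gives the relay stannane F10, iodination gives the relay iodide F11, and Negishi coupling gives the relay ester F12. Epoxidation gives the relay epoxide F13 (not isolated) and then the relay hydroxy lactone F14, acetylation gives the relay triacetate F15, and DBU gives the 17R relay triacetate F16. With the second-generation Hoveyda–Grubbs catalyst in dilute toluene, the ruthenium loads at the unhindered terminal allyl ether of F16, expels 2,5-dihydrofuran and so arrives as the C6 alkylidene next to C7. Ring closure onto the 1,1-disubstituted C5 olefin then gives 27.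

## Further compounds

F1 | step 5 | (2E)-4-{[tert-butyl(dimethyl)silyl]oxy}-2-methylbut-2-enal | O=C/C(C)=C/CO[Si](C)(C)C(C)(C)C
F2 | step 5 | (2R,3E)-5-{[tert-butyl(dimethyl)silyl]oxy}-3-methylpent-3-en-2-ol | C[C@@H](O)/C(C)=C/CO[Si](C)(C)C(C)(C)C
F3 | step 5 | (1E)-1-{[(2R,3E)-5-{[tert-butyl(dimethyl)silyl]oxy}-3-methylpent-3-en-2-yl]oxy}-2,6-dimethylhepta-1,6-dien-3-one | C=C(C)CCC(=O)/C(C)=C/O[C@H](C)/C(C)=C/CO[Si](C)(C)C(C)(C)C
F4 | step 5 | (2R,3S,4E)-3-({[tert-butyl(dimethyl)silyl]oxy}methyl)-2,4-dimethyl-2-(4-methylpent-4-enoyl)hex-4-enal | O=C[C@](C)(C(=O)CCC(C)=C)[C@@H](CO[Si](C)(C)C(C)(C)C)/C(C)=C/C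
F5 | step 5 | (6R,7S)-6-[(2S,3E)-1-{[tert-butyl(dimethyl)silyl]oxy}-3-methylpent-3-en-2-yl]-7-hydroxy-2,6-dimethyldeca-1,9-dien-5-one | C=CC[C@H](O)[C@](C)(C(=O)CCC(C)=C)[C@@H](CO[Si](C)(C)C(C)(C)C)/C(C)=C/C
F6 | step 16 | (1R)-1-[(1S,2S,6S)-6-acetoxy-2-[(1R,2E,4E)-2-(3-tert-butoxy-3-oxoprop-1-en-2-yl)-1-hydroxyhexa-2,4-dien-1-yl]-1,3-dimethylcyclohex-3-en-1-yl]-4-methylpent-4-en-1-yl acetate | CC(=O)O[C@H]1CC=C(C)[C@H]([C@@H](O)/C(=C/C=C/C)C(=C)C(=O)OC(C)(C)C)[C@@]1(C)[C@H](OC(C)=O)CCC(C)=C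
F7 | step 20 | (3E)-5-(prop-2-en-1-yloxy)pent-3-en-1-yne | C#C/C=C/COCC=C
F8 | step 20 | (3E)-1-iodo-5-(prop-2-en-1-yloxy)pent-3-en-1-yne | IC#C/C=C/COCC=C
F9 | step 20 | relay propargylic alcohol (19 with the terminal CH3 replaced by CH2OCH2CH=CH2) | CC(=O)O[C@H]1CC=C(C)[C@H]([C@@H](O)C#C/C=C/COCC=C)[C@@]1(C)[C@H](OC(C)=O)CCC(C)=C
F10 | step 20 | relay stannane (20 with the terminal CH3 replaced by CH2OCH2CH=CH2) | CC(=O)O[C@H]1CC=C(C)[C@H]([C@@H](O)/C(=C/C=C/COCC=C)[Sn](CCCC)(CCCC)CCCC)[C@@]1(C)[C@H](OC(C)=O)CCC(C)=C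
F11 | step 20 | relay iodide (21 with the terminal CH3 replaced by CH2OCH2CH=CH2) | CC(=O)O[C@H]1CC=C(C)[C@H]([C@@H](O)/C(I)=C/C=C/COCC=C)[C@@]1(C)[C@H](OC(C)=O)CCC(C)=C
F12 | step 20 | relay ester (22 with the terminal CH3 replaced by CH2OCH2CH=CH2, both C17 epimers) | CC(=O)O[C@H]1CC=C(C)[C@H]([C@@H](O)/C(=C/C=C/COCC=C)C(C)C(=O)OC(C)(C)C)[C@@]1(C)[C@H](OC(C)=O)CCC(C)=C
F13 | step 20 | relay epoxide (23 with the terminal CH3 replaced by CH2OCH2CH=CH2) | CC(=O)O[C@H]1CC=C(C)[C@H]([C@@H](O)[C@]2(O[C@@H]2/C=C/COCC=C)C(C)C(=O)OC(C)(C)C)[C@@]1(C)[C@H](OC(C)=O)CCC(C)=C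
F14 | step 20 | relay hydroxy lactone (24 with the terminal CH3 replaced by CH2OCH2CH=CH2) | CC(=O)O[C@H]1CC=C(C)[C@H]([C@@H](O)[C@@]2(O)[C@H](/C=C/COCC=C)OC(=O)C2C)[C@@]1(C)[C@H](OC(C)=O)CCC(C)=C
F15 | step 20 | relay triacetate (25 with the terminal CH3 replaced by CH2OCH2CH=CH2) | CC(=O)O[C@H]1CC=C(C)[C@H]([C@@H](OC(C)=O)[C@@]2(O)[C@H](/C=C/COCC=C)OC(=O)C2C)[C@@]1(C)[C@H](OC(C)=O)CCC(C)=C
F16 | step 20 | 17R relay triacetate (26 with the terminal CH3 replaced by CH2OCH2CH=CH2) | CC(=O)O[C@H]1CC=C(C)[C@H]([C@@H](OC(C)=O)[C@@]2(O)[C@H](/C=C/COCC=C)OC(=O)[C@@H]2C)[C@@]1(C)[C@H](OC(C)=O)CCC(C)=C
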